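## Structural features

The target is a 2-aryl-2,3-dihydrobenzofuran neolignan ester. A benzene ring A is fused to a dihydrofuran ring (O1, C2, C3, C3a, C7a). C2 carries the 4-hydroxy-3-methoxyphenyl ring D, C3 carries the oxymethyl carbon C9 esterified with 4-hydroxybenzoic acid, C7 carries a methoxy group and C5 a (Z)-3-oxoprop-1-enyl chain. The only stereocentres are the adjacent C2 (S) and C3 (R), with ring D and C9 trans. The fragile elements are the Z-enal (it goes to the E isomer with acid, base, nucleophiles or light), the primary aryl ester at C9, the benzylic C2–O1 bond para to the ring D oxygen (it can ionise in acid), and two free phenols. Because reionisation at C2 only returns the more stable trans ring, the real stereochemical problem is the absolute configuration at C3; the second problem is carrying a Z-enal through an acylation and a deprotection. The key step exploits the C2/C3 pattern: C3 bears a one-carbon oxygenated arm (C9) and C2 bears both O1 and the cation-stabilising ring D, which is what is left when formaldehyde and the ring A phenol oxygen add across the C2=C3 bond of a stilbene.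

## Logic of the disconnections

17 to 16: the two phenolic O–Si bonds are cut. Aryl silyl ethers fall to buffered fluoride, which leaves an aryl ester and an enal alone, so the free phenols never meet oxidants, bases or acylating agents. The demand is a last step that is near neutral, cold and dark, because 16 already holds the Z-enal.

16 to 11 and 14 (14 to 12): the C9 O–acyl bond is cut. 11 has a single hydroxyl and 14 has its phenol silylated, so the coupling is unambiguous and the third aromatic ring arrives convergently. The demand is an acylation without strong nucleophilic catalysts that could add reversibly to the enal.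

11 to 10 to 9 to 8: the side-chain C=C bond is cut back to the formyl group of 8, with two redox adjustments. The Z geometry comes from a kinetically controlled olefination. Reduction to 10 followed by allylic-selective oxidation tells the allylic hydroxyl from the C9 hydroxyl without protecting groups. The demand is Z-selective olefination beside a free alcohol and an oxidation that keeps the Z geometry.

8 to 5 and 6: C3–C9 and O1–C2 are cut. This removes the dihydrofuran ring, two skeletal bonds and both stereocentres in one operation and leaves an achiral E-stilbene plus formaldehyde. The demands are: formaldehyde must bond to C3 and not C2; the alkene face at C3 must be chosen by the catalyst; the silylated ring A oxygen must act as internal nucleophile; and the silyl group it sheds must be collected (it is expected on the C9 oxygen, as 7, and is hydrolysed in the quench).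

5 to 2 and 4: the bond between ring A (C3a) and the alkene carbon C3 is cut. Both halves are simple vanillin-type aromatics. The demand is a Heck coupling that is terminal-selective and E-selective and mild enough for the labile silyl ether ortho to the iodide.

2 to 1 and 4 to 3: the O–Si bonds are cut. Two different silyl groups are used on purpose: the smaller one on ring A must leave in the ring closure, the bulkier one on ring D must survive to the end.

## Other disconnections considered

Alternative 1: The cut is C2–C3 and O1–C2, a (4+1) assembly. Cs2CO3 would expel sulfinate from sulfonyl phenol A2 to give ortho-quinone methide A4 and would deprotonate chiral benzylsulfonium salt A3 (the one antipode that gives the drawn 2S,3R product). The ylide carbon adds to the methide carbon (C2–C3) and the phenoxide then displaces the sulfide at C2 (O1–C2), giving A1.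
- In favour: annulation of ortho-quinone methides with sulfur ylides to trans-2,3-dihydrobenzofurans is an established reaction class, so on precedent this plan is the better one. The trans outcome follows from the anti betaine and is the equal of the chosen plan. A1 already carries the C9 ester, which saves the late acylation.
- Against: the chirality comes from a stoichiometric sulfide, and semi-stabilised benzyl ylides usually pass it on less well than stabilised ones. A2 has an acyloxy group beta to the sulfonyl carbon, so base can eliminate the carboxylate, or A4 can tautomerise to a vinylphenol. With the ester in place, the C5 bromide of A1 must become the Z-enal without hydride reagents.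
- Comparison: on structure, both plans close the dihydrofuran in the key step, this one from two elaborate fragments and the chosen one from a stilbene and formaldehyde. On mechanism, this one is anionic and avoids the acid-sensitivity questions, while the chosen one is catalytic in the chiral agent. On step economy the two are about equal, since making A2 and A3 offsets the shorter end game.

Alternative 2: The cut is C3–C3a; the dihydrofuran is derived from the pyranone ring of flavanone A6 by ring contraction. With PhI(OAc)2 and H2SO4 in trimethyl orthoformate, the enol ether of A6 would be attacked at C3 by iodine. The ring A carbon then shifts from the carbonyl carbon to C3 as iodobenzene leaves, and the old carbonyl carbon becomes the methyl ester C9 of A5.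
- In favour: this oxidative ring contraction is well known for flavanones, so on precedent it is better than the chosen plan. Enantioenriched flavanones are accessible by established asymmetric catalysis. The C3 ester is epimerisable, so the trans ring is thermodynamic, equal to the chosen plan.
- Against: the electron-rich ring D can migrate instead or the flavanone can be dehydrogenated, which is why ring D carries a pivalate. Strong acid threatens C2 through reversible opening of the benzylic ether. Afterwards the ester must be reduced, the pivalate exchanged (it cannot be removed at the end next to the C9 aryl ester) and the bromide converted into the Z-enal.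
- Comparison: on structure, this plan spends steps on oxidation-state and protecting-group corrections that the chosen plan avoids, because 8 already has C9 and C5 at the right level. On mechanism, a known rearrangement is better than an unprecedented Prins closure. On step economy the chosen plan should be shorter by about three or four steps if its key step works.

Alternative 3: The cut is C3a–C4 and C7a–C7; ring A is built last around an intact dihydrofuran. Lactone A8 would be converted into silyl ketene acetal A9 (C7a=C3a), which undergoes inverse-demand (4+2) cycloaddition with bromopyrone A10. Loss of CO2 and silanol then gives the aromatic product A7.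
- In favour: the key step contains no stereochemical event, and both stereocentres are set earlier in A8 by reliable chemistry, so in stereochemical security this plan is better. The regiochemistry is polarity-matched. Pyrone cycloaddition with decarboxylative aromatisation is a known class, equal or better on precedent.
- Against: C7 arrives as bromide and needs a C–O coupling; C5 arrives as an ester and needs reduction to the aldehyde level; the C9 and ring D silyl ethers of A7 must be told apart; A9 is moisture-sensitive; A8 needs its own multi-step asymmetric synthesis.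
- Comparison: on structure, the chosen plan takes ring A ready-made and fully substituted from a vanillin derivative, which this plan must rebuild. On mechanism this plan is the more predictable. On step economy it is clearly the longest of the four.

Key step: step 4

Remark on the chemistry: the sense of induction of the confined acid cannot be predicted with confidence, so the catalyst antipode that delivers 3R is assumed; both hands are available from the two BINOL enantiomers.
Remark on the chemistry: 2-methoxy-4-vinylphenol is taken as a commercial (stabilised) starting material; it replaces a two-step preparation of the same styrene from vanillin.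

## Route

Step 1
Reactants: 1 5-iodovanillin (4-hydroxy-3-iodo-5-methoxybenzaldehyde)
Product: 2 4-(tert-butyldimethylsilyloxy)-3-iodo-5-methoxybenzaldehyde
Conditions: TBSCl, imidazole, DMF, rt
Reagents that add atoms: tert-butyldimethylsilyl chloride, CC(C)(C)[Si](C)(C)Cl
Why: Standard silylation of an acidic phenol; the aldehyde and the aryl iodide are inert, and the product is kept away from aqueous base because this silyl ether of an electron-poor phenol is nucleophile-labile.

Step 2
Reactants: 3 2-methoxy-4-vinylphenol
Product: 4 triisopropyl(2-methoxy-4-vinylphenoxy)silane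
Conditions: TIPSCl, imidazole, DMF, rt
Reagents that add atoms: triisopropylsilyl chloride, CC(C)[Si](Cl)(C(C)C)C(C)C
Why: Standard phenol silylation; the bulky triisopropylsilyl group is chosen because it must survive the acid of step 4 and all later steps.

Step 3
Reactants: 2 4-(tert-butyldimethylsilyloxy)-3-iodo-5-methoxybenzaldehyde; 4 triisopropyl(2-methoxy-4-vinylphenoxy)silane
Product: 5 4-(tert-butyldimethylsilyloxy)-3-methoxy-5-[(E)-2-(3-methoxy-4-triisopropylsilyloxyphenyl)vinyl]benzaldehyde
Conditions: Pd2(dba)3 (2.5 mol%), [HP(t-Bu)3]BF4 (10 mol%), Cy2NMe, 1,4-dioxane, 50 °C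
Reagents that add atoms: none
Why: Mizoroki–Heck reaction: oxidative addition of the electron-poor aryl iodide to zerovalent palladium, syn insertion at the unsubstituted alkene carbon and syn beta-hydride elimination give the E-stilbene. The bulky electron-rich phosphine allows a low temperature, and the hindered tertiary amine base spares the labile aryl silyl ether.

Step 4
Reactants: 5 4-(tert-butyldimethylsilyloxy)-3-methoxy-5-[(E)-2-(3-methoxy-4-triisopropylsilyloxyphenyl)vinyl]benzaldehyde; 6 formaldehyde (used as dried paraformaldehyde)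
Product: 8 (2S,3R)-3-(hydroxymethyl)-7-methoxy-2-(3-methoxy-4-triisopropylsilyloxyphenyl)-2,3-dihydrobenzofuran-5-carbaldehyde, via C9 tert-butyldimethylsilyl ether 7 (not isolated)
Conditions: (CH2O)n (4 equiv), chiral IDPi acid (imidodiphosphorimidate from two 3,3'-diaryl-BINOL units with N-SO2CF3 groups, 5 mol%, hand chosen for 3R), CHCl3, −20 °C → rt; then AcOH/THF/H2O (3:1:1), rt
Reagents that add atoms: none
Why: Proposed new method: the confined acid protonates (or, after the first turnover, silylates) monomeric formaldehyde inside its chiral pocket, and the stilbene attacks it through the alkene carbon next to ring A, because only then does the positive charge fall on C2, where the para-silyloxy group of ring D stabilises it as a quinone-methide-like ion; the formyl group is meta to the alkene-bearing carbon and para to the ring A oxygen, so it does not steer by conjugation with the alkene but helps by weakening the competing donor on the ring A side. The ring A silyl ether oxygen then captures C2 in a 5-exo-trig closure and passes its silyl group to the C9 oxygen, directly or through the silylated catalyst, so 7 is expected first and the aqueous acetic acid quench frees the primary hydroxyl without touching the aryl triisopropylsilyl ether. The closest known reaction types are the catalytic asymmetric intermolecular Prins reaction of aryl alkenes with paraformaldehyde under confined chiral Brønsted acids, which ends at 1,3-dioxanes, and Prins cyclisations terminated by oxygen nucleophiles; silylium-type turnover of such acids is also established. C3 is set in the C–C bond-forming event by the face selection of the catalyst pocket. C2 follows from anti addition across the E-alkene, which places ring D and C9 trans, and if needed from reionisation of the benzylic ether, which converges on the more stable trans ring without touching C3. The step needs regioselectivity (C9 to C3), preference for formaldehyde over the aryl aldehyde and over direct protonation of the alkene, and ring closure faster than capture of the cation by a second formaldehyde. The substrate secures these through the donor pattern of ring D, the much lower electrophilicity of the donor-conjugated aryl aldehyde, the aprotic silyl-relay cycle and the five-atom tether. The silyl cap also keeps the phenol from forming a hemiformal, which would close to an isomeric oxygen heterocycle with the formaldehyde carbon next to O1.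

Step 5
Reactants: 8 (2S,3R)-3-(hydroxymethyl)-7-methoxy-2-(3-methoxy-4-triisopropylsilyloxyphenyl)-2,3-dihydrobenzofuran-5-carbaldehyde
Product: 9 methyl (Z)-3-[(2S,3R)-3-(hydroxymethyl)-7-methoxy-2-(3-methoxy-4-triisopropylsilyloxyphenyl)-2,3-dihydrobenzofuran-5-yl]prop-2-enoate
Conditions: (CF3CH2O)2P(O)CH2CO2Me, KN(SiMe3)2, 18-crown-6, THF, −78 °C
Reagents that add atoms: methyl bis(2,2,2-trifluoroethyl)phosphonoacetate, COC(=O)CP(=O)(OCC(F)(F)F)OCC(F)(F)F
Why: Still–Gennari olefination: the electron-poor phosphonate makes elimination from the first-formed adduct faster than its equilibration, which gives the Z-enoate with aryl aldehydes. The preformed phosphonate anion is too weak a base to deprotonate the C9 hydroxyl or to disturb the stereocentres.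

Step 6
Reactants: 9 methyl (Z)-3-[(2S,3R)-3-(hydroxymethyl)-7-methoxy-2-(3-methoxy-4-triisopropylsilyloxyphenyl)-2,3-dihydrobenzofuran-5-yl]prop-2-enoate
Product: 10 (Z)-3-[(2S,3R)-3-(hydroxymethyl)-7-methoxy-2-(3-methoxy-4-triisopropylsilyloxyphenyl)-2,3-dihydrobenzofuran-5-yl]prop-2-en-1-ol
Conditions: i-Bu2AlH (4 equiv), CH2Cl2, −78 °C; aq. KNaC4H4O6
Reagents that add atoms: none
Why: 1,2-Reduction of an enoate by i-Bu2AlH gives the allylic alcohol with the double-bond geometry unchanged; the aryl silyl ether and the dihydrofuran are inert at low temperature.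

Step 7
Reactants: 10 (Z)-3-[(2S,3R)-3-(hydroxymethyl)-7-methoxy-2-(3-methoxy-4-triisopropylsilyloxyphenyl)-2,3-dihydrobenzofuran-5-yl]prop-2-en-1-ol
Product: 11 (2S,3R)-3-(hydroxymethyl)-7-methoxy-2-(3-methoxy-4-triisopropylsilyloxyphenyl)-5-[(Z)-3-oxoprop-1-enyl]-2,3-dihydrobenzofuran
Conditions: MnO2 (activated, excess), CH2Cl2, rt, dark
Reagents that add atoms: none
Why: Activated MnO2 oxidises allylic alcohols much faster than saturated primary alcohols, so the C9 hydroxyl is left for step 9; the neutral heterogeneous conditions favour retention of the Z geometry.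

Step 8
Reactants: 12 4-hydroxybenzoic acid
Product: 14 4-(tert-butyldimethylsilyloxy)benzoic acid, via tert-butyldimethylsilyl 4-(tert-butyldimethylsilyloxy)benzoate 13 (not isolated)
Conditions: TBSCl (2.4 equiv), imidazole, DMF, rt; then AcOH/THF/H2O, rt
Reagents that add atoms: tert-butyldimethylsilyl chloride, CC(C)(C)[Si](C)(C)Cl
Why: Exhaustive silylation followed by selective hydrolysis of the silyl ester, which is far more labile than the aryl silyl ether.

Step 9
Reactants: 14 4-(tert-butyldimethylsilyloxy)benzoic acid; 11 (2S,3R)-3-(hydroxymethyl)-7-methoxy-2-(3-methoxy-4-triisopropylsilyloxyphenyl)-5-[(Z)-3-oxoprop-1-enyl]-2,3-dihydrobenzofuran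
Product: 16 [(2S,3R)-7-methoxy-2-(3-methoxy-4-triisopropylsilyloxyphenyl)-5-[(Z)-3-oxoprop-1-enyl]-2,3-dihydrobenzofuran-3-yl]methyl 4-(tert-butyldimethylsilyloxy)benzoate, via 4-(tert-butyldimethylsilyloxy)benzoyl chloride 15 (not isolated)
Conditions: 14, 1-chloro-N,N,2-trimethylprop-1-en-1-amine, CH2Cl2, 0 °C → rt; then 11, pyridine, CH2Cl2, 0 °C, dark
Reagents that add atoms: none
Why: The alpha-chloroenamine turns the acid into its chloride under neutral conditions, and pyridine-mediated acylation of the single primary alcohol then gives the ester. No strongly nucleophilic acyl-transfer catalyst is used, so reversible conjugate addition to the Z-enal is avoided.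

Step 10
Reactants: 16 [(2S,3R)-7-methoxy-2-(3-methoxy-4-triisopropylsilyloxyphenyl)-5-[(Z)-3-oxoprop-1-enyl]-2,3-dihydrobenzofuran-3-yl]methyl 4-(tert-butyldimethylsilyloxy)benzoate
Product: 17 [(2S,3R)-2-(4-hydroxy-3-methoxyphenyl)-7-methoxy-5-[(Z)-3-oxoprop-1-enyl]-2,3-dihydrobenzofuran-3-yl]methyl 4-hydroxybenzoate (CNP0400980.1)
Conditions: HF·pyridine, pyridine, THF, 0 °C → rt, dark
Reagents that add atoms: none
Why: Fluoride cleaves both aryl silyl ethers; the pyridine buffer keeps the medium near neutral so the aryl ester, the benzylic ether and the Z-enal should survive.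

## Compound list

1 | 5-iodovanillin (4-hydroxy-3-iodo-5-methoxybenzaldehyde) | COc1cc(C=O)cc(I)c1O | starting material
2 | 4-(tert-butyldimethylsilyloxy)-3-iodo-5-methoxybenzaldehyde | COc1cc(C=O)cc(I)c1O[Si](C)(C)C(C)(C)C | intermediate
3 | 2-methoxy-4-vinylphenol | COc1cc(C=C)ccc1O | starting material
4 | triisopropyl(2-methoxy-4-vinylphenoxy)silane | COc1cc(C=C)ccc1O[Si](C(C)C)(C(C)C)C(C)C | intermediate
5 | 4-(tert-butyldimethylsilyloxy)-3-methoxy-5-[(E)-2-(3-methoxy-4-triisopropylsilyloxyphenyl)vinyl]benzaldehyde | COc1cc(C=O)cc(/C=C/c2ccc(O[Si](C(C)C)(C(C)C)C(C)C)c(OC)c2)c1O[Si](C)(C)C(C)(C)C | intermediate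
6 | formaldehyde (used as paraformaldehyde) | C=O | starting material
7 | (2S,3R)-3-(tert-butyldimethylsilyloxymethyl)-7-methoxy-2-(3-methoxy-4-triisopropylsilyloxyphenyl)-2,3-dihydrobenzofuran-5-carbaldehyde (not isolated) | COc1cc([C@H]2Oc3c(OC)cc(C=O)cc3[C@@H]2CO[Si](C)(C)C(C)(C)C)ccc1O[Si](C(C)C)(C(C)C)C(C)C | intermediate
8 | (2S,3R)-3-(hydroxymethyl)-7-methoxy-2-(3-methoxy-4-triisopropylsilyloxyphenyl)-2,3-dihydrobenzofuran-5-carbaldehyde (trans) | COc1cc([C@H]2Oc3c(OC)cc(C=O)cc3[C@@H]2CO)ccc1O[Si](C(C)C)(C(C)C)C(C)C | intermediate
9 | methyl (Z)-3-[(2S,3R)-3-(hydroxymethyl)-7-methoxy-2-(3-methoxy-4-triisopropylsilyloxyphenyl)-2,3-dihydrobenzofuran-5-yl]prop-2-enoate | COc1cc([C@H]2Oc3c(OC)cc(/C=C\C(=O)OC)cc3[C@@H]2CO)ccc1O[Si](C(C)C)(C(C)C)C(C)C | intermediate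
10 | (Z)-3-[(2S,3R)-3-(hydroxymethyl)-7-methoxy-2-(3-methoxy-4-triisopropylsilyloxyphenyl)-2,3-dihydrobenzofuran-5-yl]prop-2-en-1-ol | COc1cc([C@H]2Oc3c(OC)cc(/C=C\CO)cc3[C@@H]2CO)ccc1O[Si](C(C)C)(C(C)C)C(C)C | intermediate
11 | (2S,3R)-3-(hydroxymethyl)-7-methoxy-2-(3-methoxy-4-triisopropylsilyloxyphenyl)-5-[(Z)-3-oxoprop-1-enyl]-2,3-dihydrobenzofuran | COc1cc([C@H]2Oc3c(OC)cc(/C=C\C=O)cc3[C@@H]2CO)ccc1O[Si](C(C)C)(C(C)C)C(C)C | intermediate
12 | 4-hydroxybenzoic acid | OC(=O)c1ccc(O)cc1 | starting material
13 | tert-butyldimethylsilyl 4-(tert-butyldimethylsilyloxy)benzoate (not isolated) | CC(C)(C)[Si](C)(C)OC(=O)c1ccc(O[Si](C)(C)C(C)(C)C)cc1 | intermediate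
14 | 4-(tert-butyldimethylsilyloxy)benzoic acid | CC(C)(C)[Si](C)(C)Oc1ccc(C(=O)O)cc1 | intermediate
15 | 4-(tert-butyldimethylsilyloxy)benzoyl chloride (not isolated) | CC(C)(C)[Si](C)(C)Oc1ccc(C(Cl)=O)cc1 | intermediate
16 | [(2S,3R)-7-methoxy-2-(3-methoxy-4-triisopropylsilyloxyphenyl)-5-[(Z)-3-oxoprop-1-enyl]-2,3-dihydrobenzofuran-3-yl]methyl 4-(tert-butyldimethylsilyloxy)benzoate | COc1cc([C@H]2Oc3c(OC)cc(/C=C\C=O)cc3[C@@H]2COC(=O)c2ccc(O[Si](C)(C)C(C)(C)C)cc2)ccc1O[Si](C(C)C)(C(C)C)C(C)C | intermediate
17 | [(2S,3R)-2-(4-hydroxy-3-methoxyphenyl)-7-methoxy-5-[(Z)-3-oxoprop-1-enyl]-2,3-dihydrobenzofuran-3-yl]methyl 4-hydroxybenzoate | COc1cc([C@H]2Oc3c(OC)cc(/C=C\C=O)cc3[C@@H]2COC(=O)c2ccc(O)cc2)ccc1O | target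

## Step count and least certain steps

Total step count: 10. Longest linear sequence: 8 steps (steps 1, 3, 4, 5, 6, 7, 9 and 10, from 1 to 17).

**Step 4 (key step, the one step outside known chemistry).**
- What may go wrong: direct protonation of the alkene followed by ring closure, which gives the ring without C9; capture of the C2 cation by a second formaldehyde, or proton loss from it, outrunning closure by the electronically deactivated and hindered silyl ether oxygen; early loss of the ring A silyl group followed by hemiformal chemistry; tying-up of the acid by the aryl aldehyde; and poor facial selectivity, because the catalyst pocket is proven for terminal aryl alkenes and not for a 1,2-diaryl alkene.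
- Fallback (known chemistry), setting out from 4 and 1 and returning at 8. Ozonolysis of 4 with a NaBH4 quench gives [3-methoxy-4-(triisopropylsilyloxy)phenyl]methanol F1. Mitsunobu etherification of 1 with F1 (PPh3, diisopropyl azodicarboxylate) gives 3-iodo-5-methoxy-4-{[3-methoxy-4-(triisopropylsilyloxy)phenyl]methoxy}benzaldehyde F2. Palladium-catalysed coupling of the aryl iodide with methyl diazoacetate (Pd(PPh3)4, Ag2CO3, Et3N) gives methyl 2-diazo-2-[5-formyl-3-methoxy-2-{[3-methoxy-4-(triisopropylsilyloxy)phenyl]methoxy}phenyl]acetate F3. Dirhodium tetrakis[N-phthaloyl-(R)-tert-leucinate], Rh2(R-PTTL)4, or its antipode, whichever gives the 2S centre, inserts the carbenoid into the benzylic ether C–H bond to give the cis ester methyl (2S,3R)-5-formyl-7-methoxy-2-[3-methoxy-4-(triisopropylsilyloxy)phenyl]-2,3-dihydrobenzofuran-3-carboxylate F4. Catalytic NaOMe in MeOH/THF at 0 °C epimerises C3 to the trans ester methyl (2S,3S)-5-formyl-7-methoxy-2-[3-methoxy-4-(triisopropylsilyloxy)phenyl]-2,3-dihydrobenzofuran-3-carboxylate F5. i-Bu2AlH reduces ester and aldehyde to [(2S,3R)-5-(hydroxymethyl)-7-methoxy-2-(3-methoxy-4-triisopropylsilyloxyphenyl)-2,3-dihydrobenzofuran-3-yl]methanol F6, and MnO2 re-oxidises only the benzylic alcohol to give 8.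

**Step 3 (Heck coupling).**
- What may go wrong: slow coupling at the iodide flanked by the bulky silyl ether, loss of the labile ring A silyl group under the basic conditions, or arylation at the internal alkene carbon of the electron-rich styrene.
- Fallback, setting out from 4 and 1 and returning at 5. Cross-metathesis of 4 with 4,4,5,5-tetramethyl-2-vinyl-1,3,2-dioxaborolane (second-generation Grubbs catalyst, RuCl2(H2IMes)(PCy3)(=CHPh)) gives 2-[(E)-2-(3-methoxy-4-triisopropylsilyloxyphenyl)vinyl]-4,4,5,5-tetramethyl-1,3,2-dioxaborolane F7. Suzuki–Miyaura coupling of F7 with the free phenol 1 (Pd(dppf)Cl2, K3PO4, dioxane/H2O) gives 4-hydroxy-3-methoxy-5-[(E)-2-(3-methoxy-4-triisopropylsilyloxyphenyl)vinyl]benzaldehyde F8, which is silylated (TBSCl, imidazole) to 5.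

**Step 7 (allylic oxidation).**
- What may go wrong: Z to E isomerisation on the oxidant surface or during a slow reaction, and slow competing oxidation of the C9 alcohol.
- Fallback, setting out from 8 and returning at 11; the aldehyde level is reached by reduction and not by oxidation. Z-selective Horner–Wadsworth–Emmons olefination of 8 with bis(2,2,2-trifluoroethyl) [2-(methoxy(methyl)amino)-2-oxoethyl]phosphonate (KN(SiMe3)2, 18-crown-6, THF, −78 °C) gives (Z)-3-[(2S,3R)-3-(hydroxymethyl)-7-methoxy-2-(3-methoxy-4-triisopropylsilyloxyphenyl)-2,3-dihydrobenzofuran-5-yl]-N-methoxy-N-methylprop-2-enamide F9. i-Bu2AlH at −78 °C then gives 11 directly, because the chelated tetrahedral intermediate collapses only on work-up.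

**Step 9 (acylation beside the Z-enal).**
- What may go wrong: base- or nucleophile-induced Z to E isomerisation of the enal during acylation, or incomplete acylation under the deliberately mild conditions.
- Fallback, setting out from 8 and returning at 16; the ester is installed before any enal exists. Carbodiimide coupling of 8 with 14 (4-(dimethylamino)pyridine catalysis is harmless at this stage) gives [(2S,3R)-5-formyl-7-methoxy-2-(3-methoxy-4-triisopropylsilyloxyphenyl)-2,3-dihydrobenzofuran-3-yl]methyl 4-(tert-butyldimethylsilyloxy)benzoate F10. Stork–Zhao olefination (ylide from (iodomethyl)triphenylphosphonium iodide and NaN(SiMe3)2, THF, −78 °C) gives [(2S,3R)-5-[(Z)-2-iodovinyl]-7-methoxy-2-(3-methoxy-4-triisopropylsilyloxyphenyl)-2,3-dihydrobenzofuran-3-yl]methyl 4-(tert-butyldimethylsilyloxy)benzoate F11. Palladium-catalysed formylation of the vinyl iodide with CO and Bu3SnH (Pd(PPh3)4), with retention of geometry, gives 16.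

**Step 10 (final desilylation).**
- What may go wrong: Z to E isomerisation of the push-pull enal, or cleavage or migration of the C9 ester while the hindered triisopropylsilyl ether is being removed.
- Fallback, setting out from 8 and returning at 17; the phenols are freed before the enal is made. 8 is taken through [(2S,3R)-5-formyl-7-methoxy-2-(3-methoxy-4-triisopropylsilyloxyphenyl)-2,3-dihydrobenzofuran-3-yl]methyl 4-(tert-butyldimethylsilyloxy)benzoate F10 to [(2S,3R)-5-[(Z)-2-iodovinyl]-7-methoxy-2-(3-methoxy-4-triisopropylsilyloxyphenyl)-2,3-dihydrobenzofuran-3-yl]methyl 4-(tert-butyldimethylsilyloxy)benzoate F11 as above. F11 is desilylated with HF·pyridine to [(2S,3R)-2-(4-hydroxy-3-methoxyphenyl)-5-[(Z)-2-iodovinyl]-7-methoxy-2,3-dihydrobenzofuran-3-yl]methyl 4-hydroxybenzoate F12, and the same palladium-catalysed formylation (CO, Bu3SnH, Pd(PPh3)4) is run last to give 17.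

## Further compounds

F1 | step 4 | [3-methoxy-4-(triisopropylsilyloxy)phenyl]methanol | COc1cc(CO)ccc1O[Si](C(C)C)(C(C)C)C(C)C
F2 | step 4 | 3-iodo-5-methoxy-4-{[3-methoxy-4-(triisopropylsilyloxy)phenyl]methoxy}benzaldehyde | COc1cc(C=O)cc(I)c1OCc1ccc(O[Si](C(C)C)(C(C)C)C(C)C)c(OC)c1
F3 | step 4 | methyl 2-diazo-2-[5-formyl-3-methoxy-2-{[3-methoxy-4-(triisopropylsilyloxy)phenyl]methoxy}phenyl]acetate | COC(=O)C(=[N+]=[N-])c1cc(C=O)cc(OC)c1OCc1ccc(O[Si](C(C)C)(C(C)C)C(C)C)c(OC)c1
F4 | step 4 | methyl (2S,3R)-5-formyl-7-methoxy-2-[3-methoxy-4-(triisopropylsilyloxy)phenyl]-2,3-dihydrobenzofuran-3-carboxylate (cis) | COc1cc([C@H]2Oc3c(OC)cc(C=O)cc3[C@H]2C(=O)OC)ccc1O[Si](C(C)C)(C(C)C)C(C)C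
F5 | step 4 | methyl (2S,3S)-5-formyl-7-methoxy-2-[3-methoxy-4-(triisopropylsilyloxy)phenyl]-2,3-dihydrobenzofuran-3-carboxylate (trans) | COc1cc([C@H]2Oc3c(OC)cc(C=O)cc3[C@@H]2C(=O)OC)ccc1O[Si](C(C)C)(C(C)C)C(C)C
F6 | step 4 | [(2S,3R)-5-(hydroxymethyl)-7-methoxy-2-(3-methoxy-4-triisopropylsilyloxyphenyl)-2,3-dihydrobenzofuran-3-yl]methanol | COc1cc([C@H]2Oc3c(OC)cc(CO)cc3[C@@H]2CO)ccc1O[Si](C(C)C)(C(C)C)C(C)C
F7 | step 3 | 2-[(E)-2-(3-methoxy-4-triisopropylsilyloxyphenyl)vinyl]-4,4,5,5-tetramethyl-1,3,2-dioxaborolane | COc1cc(/C=C/B2OC(C)(C)C(C)(C)O2)ccc1O[Si](C(C)C)(C(C)C)C(C)C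
F8 | step 3 | 4-hydroxy-3-methoxy-5-[(E)-2-(3-methoxy-4-triisopropylsilyloxyphenyl)vinyl]benzaldehyde | COc1cc(C=O)cc(/C=C/c2ccc(O[Si](C(C)C)(C(C)C)C(C)C)c(OC)c2)c1O
F9 | step 7 | (Z)-3-[(2S,3R)-3-(hydroxymethyl)-7-methoxy-2-(3-methoxy-4-triisopropylsilyloxyphenyl)-2,3-dihydrobenzofuran-5-yl]-N-methoxy-N-methylprop-2-enamide | COc1cc([C@H]2Oc3c(OC)cc(/C=C\C(=O)N(C)OC)cc3[C@@H]2CO)ccc1O[Si](C(C)C)(C(C)C)C(C)C
F10 | step 9 | [(2S,3R)-5-formyl-7-methoxy-2-(3-methoxy-4-triisopropylsilyloxyphenyl)-2,3-dihydrobenzofuran-3-yl]methyl 4-(tert-butyldimethylsilyloxy)benzoate | COc1cc([C@H]2Oc3c(OC)cc(C=O)cc3[C@@H]2COC(=O)c2ccc(O[Si](C)(C)C(C)(C)C)cc2)ccc1O[Si](C(C)C)(C(C)C)C(C)C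
F11 | step 9 | [(2S,3R)-5-[(Z)-2-iodovinyl]-7-methoxy-2-(3-methoxy-4-triisopropylsilyloxyphenyl)-2,3-dihydrobenzofuran-3-yl]methyl 4-(tert-butyldimethylsilyloxy)benzoate | COc1cc([C@H]2Oc3c(OC)cc(/C=C\I)cc3[C@@H]2COC(=O)c2ccc(O[Si](C)(C)C(C)(C)C)cc2)ccc1O[Si](C(C)C)(C(C)C)C(C)C
F12 | step 10 | [(2S,3R)-2-(4-hydroxy-3-methoxyphenyl)-5-[(Z)-2-iodovinyl]-7-methoxy-2,3-dihydrobenzofuran-3-yl]methyl 4-hydroxybenzoate | COc1cc([C@H]2Oc3c(OC)cc(/C=C\I)cc3[C@@H]2COC(=O)c2ccc(O)cc2)ccc1O
A1 | alternative 1 | [(2S,3R)-5-bromo-7-methoxy-2-(3-methoxy-4-triisopropylsilyloxyphenyl)-2,3-dihydrobenzofuran-3-yl]methyl 4-(triisopropylsilyloxy)benzoate (trans) | COc1cc([C@H]2Oc3c(OC)cc(Br)cc3[C@@H]2COC(=O)c2ccc(O[Si](C(C)C)(C(C)C)C(C)C)cc2)ccc1O[Si](C(C)C)(C(C)C)C(C)C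
A2 | alternative 1 | 2-(5-bromo-2-hydroxy-3-methoxyphenyl)-2-(4-methylphenylsulfonyl)ethyl 4-(triisopropylsilyloxy)benzoate (racemic) | COc1cc(Br)cc(C(COC(=O)c2ccc(O[Si](C(C)C)(C(C)C)C(C)C)cc2)S(=O)(=O)c2ccc(C)cc2)c1O
A3 | alternative 1 | trans-1-[(3-methoxy-4-triisopropylsilyloxyphenyl)methyl]-2,5-dimethylthiolan-1-ium trifluoromethanesulfonate (one hand of a C2-symmetric sulfide; the SMILES omits its configuration) | CC1CCC(C)[S+]1Cc1ccc(O[Si](C(C)C)(C(C)C)C(C)C)c(OC)c1.[O-]S(=O)(=O)C(F)(F)F
A4 | alternative 1 | 2-[4-bromo-2-methoxy-6-oxocyclohexa-2,4-dien-1-ylidene]ethyl 4-(triisopropylsilyloxy)benzoate, the transient ortho-quinone methide from A2 | O=C1C(OC)=CC(Br)=CC1=CCOC(=O)c1ccc(O[Si](C(C)C)(C(C)C)C(C)C)cc1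
A5 | alternative 2 | methyl (2S,3S)-5-bromo-7-methoxy-2-(3-methoxy-4-pivaloyloxyphenyl)-2,3-dihydrobenzofuran-3-carboxylate (trans) | COc1cc([C@H]2Oc3c(OC)cc(Br)cc3[C@@H]2C(=O)OC)ccc1OC(=O)C(C)(C)C
A6 | alternative 2 | (2S)-6-bromo-8-methoxy-2-(3-methoxy-4-pivaloyloxyphenyl)chroman-4-one | COc1cc([C@@H]2CC(=O)c3cc(Br)cc(OC)c3O2)ccc1OC(=O)C(C)(C)C
A7 | alternative 3 | methyl (2S,3R)-7-bromo-2-(3-methoxy-4-triisopropylsilyloxyphenyl)-3-(triisopropylsilyloxymethyl)-2,3-dihydrobenzofuran-5-carboxylate (trans) | COc1cc([C@H]2Oc3c(Br)cc(C(=O)OC)cc3[C@@H]2CO[Si](C(C)C)(C(C)C)C(C)C)ccc1O[Si](C(C)C)(C(C)C)C(C)C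
A8 | alternative 3 | (4R,5S)-5-(3-methoxy-4-triisopropylsilyloxyphenyl)-4-(triisopropylsilyloxymethyl)oxolan-2-one | COc1cc([C@H]2OC(=O)C[C@@H]2CO[Si](C(C)C)(C(C)C)C(C)C)ccc1O[Si](C(C)C)(C(C)C)C(C)C
A9 | alternative 3 | (2S,3R)-5-(tert-butyldimethylsilyloxy)-2-(3-methoxy-4-triisopropylsilyloxyphenyl)-3-(triisopropylsilyloxymethyl)-2,3-dihydrofuran | COc1cc([C@H]2OC(O[Si](C)(C)C(C)(C)C)=C[C@@H]2CO[Si](C(C)C)(C(C)C)C(C)C)ccc1O[Si](C(C)C)(C(C)C)C(C)C
A10 | alternative 3 | methyl 3-bromo-2-oxo-2H-pyran-5-carboxylate | COC(=O)C1=COC(=O)C(Br)=C1
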